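**Retrosynthetic overview**

1. Tetraphlorethol C (16) comes from its nonamethyl ether 15 by global O-demethylation; the rings are lettered A to D from the 3,5-dihydroxyphenoxy end.
2. 15 comes from tridepside 12 by loss of three CO, one per ester. Each ether oxygen of the target joins a carbon flanked by two oxygenated carbons (C1 of rings B, C and D) to a carbon with two free ortho positions (C1 of ring A, C4 of rings B and C). That is the pattern of a 4-O-aroylated syringate unit minus its carbonyl carbon.
3. 12 comes from ring D phenol 3, two units of 4-O-benzylsyringic acid 6 (ring C, then ring B) and 3,5-dimethoxybenzoic acid 11 (ring A), joined by esterification and hydrogenolysis in the order D, C, B, A.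
4. No ring is formed anywhere in the route. The four benzene rings come from the starting materials, and the head-to-tail order is fixed in the ester chain before any aryl C–O bond is made.

Key step: step 8

Remark: the three ester links of 12 are taken to contract from the A–B end inward (via 13 and 14); any other order should pass through positional isomers of these and converge on the same product 15.

**Route**

Step 1
Reactants: 1 2,4,6-trimethoxybenzaldehyde
Product: 3 2,4,6-trimethoxyphenol, via aryl formate 2 (not isolated)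
Conditions: mCPBA, CH2Cl2, 0 °C → rt; then MeOH, HCl (cat.), rt, under argon
Reagents that add atoms: mCPBA (3-chloroperoxybenzoic acid), O=C(OO)c1cccc(Cl)c1
Why: Baeyer–Villiger (Dakin-type) oxidation, in which the electron-rich aryl group migrates in preference to hydrogen, followed by acid-catalysed methanolysis of the aryl formate, which keeps the oxidation-prone phenol away from basic aerobic conditions.

Step 2
Reactants: 4 syringic acid
Product: 6 4-(benzyloxy)-3,5-dimethoxybenzoic acid, via dibenzylated syringate 5 (not isolated)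
Conditions: BnBr (2.3 equiv), K2CO3, acetone, reflux; filter, evaporate; then NaOH, THF/H2O, 60 °C; HCl to pH 2
Reagents that add atoms: benzyl bromide, BrCc1ccccc1; sodium hydroxide, [Na+].[OH-]
Why: Williamson alkylation of both the phenoxide and the carboxylate, then saponification, which cleaves only the benzyl ester because the benzyl aryl ether is inert to hydroxide.

Step 3
Reactants: 6 4-(benzyloxy)-3,5-dimethoxybenzoic acid; 3 2,4,6-trimethoxyphenol
Product: 7 2,4,6-trimethoxyphenyl 4-(benzyloxy)-3,5-dimethoxybenzoate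
Conditions: DIC, DMAP (cat.), CH2Cl2, 0 °C → rt
Reagents that add atoms: none
Why: Steglich esterification, in which the O-acylisourea is relayed through the acylpyridinium ion to the phenol, whose two ortho methoxy groups are small enough not to block O-acylation.

Step 4
Reactants: 7 2,4,6-trimethoxyphenyl 4-(benzyloxy)-3,5-dimethoxybenzoate
Product: 8 2,4,6-trimethoxyphenyl 4-hydroxy-3,5-dimethoxybenzoate
Conditions: H2 (1 atm), 10% Pd/C, EtOAc/THF, rt
Reagents that add atoms: none
Why: Hydrogenolysis of the benzyl aryl ether over palladium on carbon; the aryl ester and the methyl ethers are inert in this non-nucleophilic, neutral medium.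

Step 5
Reactants: 8 2,4,6-trimethoxyphenyl 4-hydroxy-3,5-dimethoxybenzoate; 6 4-(benzyloxy)-3,5-dimethoxybenzoic acid
Product: 9 2,6-dimethoxy-4-[(2,4,6-trimethoxyphenoxy)carbonyl]phenyl 4-(benzyloxy)-3,5-dimethoxybenzoate
Conditions: DIC, DMAP (cat.), CH2Cl2, 0 °C → rt
Reagents that add atoms: none
Why: Steglich esterification as in step 3; the 4-hydroxyl is made more acidic by the para ester and should be acylated by the acylpyridinium ion at low temperature faster than the existing aryl ester can exchange.

Step 6
Reactants: 9 2,6-dimethoxy-4-[(2,4,6-trimethoxyphenoxy)carbonyl]phenyl 4-(benzyloxy)-3,5-dimethoxybenzoate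
Product: 10 2,6-dimethoxy-4-[(2,4,6-trimethoxyphenoxy)carbonyl]phenyl 4-hydroxy-3,5-dimethoxybenzoate
Conditions: H2 (1 atm), 10% Pd/C, EtOAc/THF, rt
Reagents that add atoms: none
Why: Hydrogenolysis of the benzyl aryl ether as in step 4, leaving both aryl ester links untouched.

Step 7
Reactants: 10 2,6-dimethoxy-4-[(2,4,6-trimethoxyphenoxy)carbonyl]phenyl 4-hydroxy-3,5-dimethoxybenzoate; 11 3,5-dimethoxybenzoic acid
Product: 12 tridepside, 2,4,6-trimethoxyphenyl 4-({4-[(3,5-dimethoxybenzoyl)oxy]-3,5-dimethoxybenzoyl}oxy)-3,5-dimethoxybenzoate (ring order A–CO–O–B–CO–O–C–CO–O–D)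
Conditions: DIC, DMAP (cat.), CH2Cl2, 0 °C → rt
Reagents that add atoms: none
Why: Steglich esterification of the last free phenol, which completes the ester chain that encodes the ring order.

Step 8
Reactants: 12 tridepside
Product: 15 nona-O-methyltetraphlorethol C, 1,3,5-trimethoxy-2-{4-[4-(3,5-dimethoxyphenoxy)-3,5-dimethoxyphenoxy]-3,5-dimethoxyphenoxy}benzene, via monoether diester 13 (not isolated), via diether monoester 14 (not isolated)
Conditions: Ni(cod)2 (30 mol %, 10 mol % per ester), 3,4-bis(dicyclohexylphosphino)thiophene (dcypt, 60 mol %), anhydrous K3PO4, mesitylene (0.01 M), 150 °C, slow argon sweep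
Reagents that add atoms: none
Why: Proposed new method: zerovalent nickel carrying the chelating bisphosphine should insert into each acyl C–O bond to give an acyl aryloxide complex of divalent nickel, the carbonyl should migrate to the metal and leave as CO, and reductive elimination from the resulting aryl nickel aryloxide should form the aryl C–O bond, three times over, at C1 of ring A and at C4 of rings B and C. The closest known reaction type is the nickel- or palladium-catalysed decarbonylative etherification of single aryl esters, established mainly for azine carboxylates and electron-poor aroyl groups, so its extension to three electron-rich benzoate links in one substrate is untested. No ring is closed and no stereocentre is formed. The step needs insertion at the acyl C–O bonds and not at the aryl C–O or methyl ether bonds; the ester-bearing aryl carbons are shielded by two ortho methoxy groups and are electron rich, and methoxy groups on simple benzene rings are not expected to be cleaved by a nickel bisphosphine catalyst without a Lewis acid or a reductant. It also needs each aryloxide to stay on the nickel that carries its aryl partner, since exchange between metal centres would shuffle the ring order; the chelating ligand leaves no open site for bridging, an ortho methoxy oxygen can hold the aryloxide on the metal, and high dilution without free phenol disfavours the bimolecular exchange against the unimolecular reductive elimination. The argon sweep removes CO so that it does not tie up zerovalent nickel as carbonyl complexes, and the meta placement of the methoxy groups on every nickel-bound aryl carbon leaves that carbon unhindered for the C–O reductive elimination.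

Step 9
Reactants: 15 nona-O-methyltetraphlorethol C
Product: 16 tetraphlorethol C
Conditions: BBr3 (excess, about 2 equiv per OMe), CH2Cl2, −78 °C → rt; then H2O, 0 °C; EtOAc extraction and Sephadex LH-20 (MeOH) under argon
Reagents that add atoms: none
Why: Lewis acid-mediated cleavage of aryl methyl ethers, in which BBr3 binds each methoxy oxygen and bromide removes the methyl group by SN2, while the diaryl ether C–O bonds offer bromide no sp3 carbon and should stay intact.

**Compound list**

1 | 2,4,6-trimethoxybenzaldehyde | COc1cc(OC)c(C=O)c(OC)c1 | starting material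
2 | 2,4,6-trimethoxyphenyl formate | COc1cc(OC)c(OC=O)c(OC)c1 | intermediate
3 | 2,4,6-trimethoxyphenol | COc1cc(OC)c(O)c(OC)c1 | intermediate
4 | syringic acid (4-hydroxy-3,5-dimethoxybenzoic acid) | COc1cc(C(=O)O)cc(OC)c1O | starting material
5 | benzyl 4-(benzyloxy)-3,5-dimethoxybenzoate | COc1cc(C(=O)OCc2ccccc2)cc(OC)c1OCc1ccccc1 | intermediate
6 | 4-(benzyloxy)-3,5-dimethoxybenzoic acid | COc1cc(C(=O)O)cc(OC)c1OCc1ccccc1 | intermediate
7 | 2,4,6-trimethoxyphenyl 4-(benzyloxy)-3,5-dimethoxybenzoate | COc1cc(OC)c(OC(=O)c2cc(OC)c(OCc3ccccc3)c(OC)c2)c(OC)c1 | intermediate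
8 | 2,4,6-trimethoxyphenyl 4-hydroxy-3,5-dimethoxybenzoate | COc1cc(OC)c(OC(=O)c2cc(OC)c(O)c(OC)c2)c(OC)c1 | intermediate
9 | 2,6-dimethoxy-4-[(2,4,6-trimethoxyphenoxy)carbonyl]phenyl 4-(benzyloxy)-3,5-dimethoxybenzoate | COc1cc(OC)c(OC(=O)c2cc(OC)c(OC(=O)c3cc(OC)c(OCc4ccccc4)c(OC)c3)c(OC)c2)c(OC)c1 | intermediate
10 | 2,6-dimethoxy-4-[(2,4,6-trimethoxyphenoxy)carbonyl]phenyl 4-hydroxy-3,5-dimethoxybenzoate | COc1cc(OC)c(OC(=O)c2cc(OC)c(OC(=O)c3cc(OC)c(O)c(OC)c3)c(OC)c2)c(OC)c1 | intermediate
11 | 3,5-dimethoxybenzoic acid | COc1cc(OC)cc(C(=O)O)c1 | starting material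
12 | tridepside, 2,4,6-trimethoxyphenyl 4-({4-[(3,5-dimethoxybenzoyl)oxy]-3,5-dimethoxybenzoyl}oxy)-3,5-dimethoxybenzoate | COc1cc(OC)cc(C(=O)Oc2c(OC)cc(C(=O)Oc3c(OC)cc(C(=O)Oc4c(OC)cc(OC)cc4OC)cc3OC)cc2OC)c1 | intermediate
13 | 2,6-dimethoxy-4-[(2,4,6-trimethoxyphenoxy)carbonyl]phenyl 4-(3,5-dimethoxyphenoxy)-3,5-dimethoxybenzoate | COc1cc(OC)cc(Oc2c(OC)cc(C(=O)Oc3c(OC)cc(C(=O)Oc4c(OC)cc(OC)cc4OC)cc3OC)cc2OC)c1 | intermediate
14 | 2,4,6-trimethoxyphenyl 4-[4-(3,5-dimethoxyphenoxy)-3,5-dimethoxyphenoxy]-3,5-dimethoxybenzoate | COc1cc(OC)cc(Oc2c(OC)cc(Oc3c(OC)cc(C(=O)Oc4c(OC)cc(OC)cc4OC)cc3OC)cc2OC)c1 | intermediate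
15 | nona-O-methyltetraphlorethol C, 1,3,5-trimethoxy-2-{4-[4-(3,5-dimethoxyphenoxy)-3,5-dimethoxyphenoxy]-3,5-dimethoxyphenoxy}benzene | COc1cc(OC)cc(Oc2c(OC)cc(Oc3c(OC)cc(Oc4c(OC)cc(OC)cc4OC)cc3OC)cc2OC)c1 | intermediate
16 | tetraphlorethol C | Oc1cc(O)cc(Oc2c(O)cc(Oc3c(O)cc(Oc4c(O)cc(O)cc4O)cc3O)cc2O)c1 | target

**Step count**

Total: 9 steps. Longest linear sequence: 8 steps (from 4 through steps 2 to 9, or from 1 through steps 1 and 3 to 9).

**Steps most likely to fail**

Step 8 (proposed new method). The catalytic cycle may stall, because oxidative addition into electron-rich benzoate links or C–O reductive elimination from divalent nickel may be too slow. The CO set free may also sequester the zerovalent nickel, or aryloxides may exchange between metal centres and scramble the ring order. The fallback uses known chemistry, sets out from phenol 3 and rejoins the route at 15: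
- Nucleophilic aromatic substitution of 3 on 4-fluoro-2,6-dimethoxybenzaldehyde (K2CO3, DMF, 120 °C, argon) should give 2,6-dimethoxy-4-(2,4,6-trimethoxyphenoxy)benzaldehyde F1.
- Baeyer–Villiger oxidation (mCPBA, CH2Cl2) should give 2,6-dimethoxy-4-(2,4,6-trimethoxyphenoxy)phenyl formate F2, and methanolysis (MeOH, HCl cat.) should give 2,6-dimethoxy-4-(2,4,6-trimethoxyphenoxy)phenol F3.
- The same substitution on F3 should give 4-[2,6-dimethoxy-4-(2,4,6-trimethoxyphenoxy)phenoxy]-2,6-dimethoxybenzaldehyde F4.
- The same oxidation should give 4-[2,6-dimethoxy-4-(2,4,6-trimethoxyphenoxy)phenoxy]-2,6-dimethoxyphenyl formate F5, and methanolysis should give 4-[2,6-dimethoxy-4-(2,4,6-trimethoxyphenoxy)phenoxy]-2,6-dimethoxyphenol F6.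
- Copper-catalysed Ullmann coupling of F6 with 1-bromo-3,5-dimethoxybenzene (copper iodide CuI, picolinic acid, K3PO4, DMSO, 100 °C) should then give 15.

Step 9. Cleavage of the nine methyl ethers may stop short as partly cleaved borates precipitate, and the free polyphenol may oxidise in air or co-elute with under-demethylated material during isolation. The fallback sets out from 15 and returns at 16. The BBr3 cleavage would be run as before, but the crude polyphenol would be acetylated at once (Ac2O, pyridine, DMAP cat., rt) to tetraphlorethol C nonaacetate F7. This derivative should be stable to air and to silica gel and should separate from incompletely demethylated acetates. Zemplén deacetylation (NaOMe cat., degassed MeOH, 0 °C, then Amberlite IR-120 in its H+ form) should release 16.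

Step 7. Acylation of the hindered, electron-poor phenol of 10 may be slow, so that DMAP-catalysed acyl transfer among its two aryl ester links scrambles the depside order. The fallback replaces the linear chain extension by a two-plus-two union; it sets out from 4 and 8 and rejoins the route at 12:
- Carboxylate alkylation of 4 (BnBr, KHCO3, DMF, rt) should give benzyl 4-hydroxy-3,5-dimethoxybenzoate F8.
- Acylation with commercial 3,5-dimethoxybenzoyl chloride (Et3N, DMAP cat., CH2Cl2) should give benzyl 4-[(3,5-dimethoxybenzoyl)oxy]-3,5-dimethoxybenzoate F9.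
- Hydrogenolysis (H2, 10% Pd/C, EtOAc) should give 4-[(3,5-dimethoxybenzoyl)oxy]-3,5-dimethoxybenzoic acid F10.
- Oxalyl chloride with DMF (cat.) in CH2Cl2 should give 4-[(3,5-dimethoxybenzoyl)oxy]-3,5-dimethoxybenzoyl chloride F11.
- The acid chloride should acylate phenol 8 (Et3N, DMAP cat., CH2Cl2, 0 °C) faster than ester exchange can occur, giving 12.

**Further compounds**

F1 | step 8 | 2,6-dimethoxy-4-(2,4,6-trimethoxyphenoxy)benzaldehyde | COc1cc(OC)c(Oc2cc(OC)c(C=O)c(OC)c2)c(OC)c1
F2 | step 8 | 2,6-dimethoxy-4-(2,4,6-trimethoxyphenoxy)phenyl formate | COc1cc(OC)c(Oc2cc(OC)c(OC=O)c(OC)c2)c(OC)c1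
F3 | step 8 | 2,6-dimethoxy-4-(2,4,6-trimethoxyphenoxy)phenol | COc1cc(OC)c(Oc2cc(OC)c(O)c(OC)c2)c(OC)c1
F4 | step 8 | 4-[2,6-dimethoxy-4-(2,4,6-trimethoxyphenoxy)phenoxy]-2,6-dimethoxybenzaldehyde | COc1cc(OC)c(Oc2cc(OC)c(Oc3cc(OC)c(C=O)c(OC)c3)c(OC)c2)c(OC)c1
F5 | step 8 | 4-[2,6-dimethoxy-4-(2,4,6-trimethoxyphenoxy)phenoxy]-2,6-dimethoxyphenyl formate | COc1cc(OC)c(Oc2cc(OC)c(Oc3cc(OC)c(OC=O)c(OC)c3)c(OC)c2)c(OC)c1
F6 | step 8 | 4-[2,6-dimethoxy-4-(2,4,6-trimethoxyphenoxy)phenoxy]-2,6-dimethoxyphenol | COc1cc(OC)c(Oc2cc(OC)c(Oc3cc(OC)c(O)c(OC)c3)c(OC)c2)c(OC)c1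
F7 | step 9 | tetraphlorethol C nonaacetate | CC(=O)Oc1cc(OC(C)=O)cc(Oc2c(OC(C)=O)cc(Oc3c(OC(C)=O)cc(Oc4c(OC(C)=O)cc(OC(C)=O)cc4OC(C)=O)cc3OC(C)=O)cc2OC(C)=O)c1
F8 | step 7 | benzyl 4-hydroxy-3,5-dimethoxybenzoate | COc1cc(C(=O)OCc2ccccc2)cc(OC)c1O
F9 | step 7 | benzyl 4-[(3,5-dimethoxybenzoyl)oxy]-3,5-dimethoxybenzoate | COc1cc(OC)cc(C(=O)Oc2c(OC)cc(C(=O)OCc3ccccc3)cc2OC)c1
F10 | step 7 | 4-[(3,5-dimethoxybenzoyl)oxy]-3,5-dimethoxybenzoic acid | COc1cc(OC)cc(C(=O)Oc2c(OC)cc(C(=O)O)cc2OC)c1
F11 | step 7 | 4-[(3,5-dimethoxybenzoyl)oxy]-3,5-dimethoxybenzoyl chloride | COc1cc(OC)cc(C(=O)Oc2c(OC)cc(C(=O)Cl)cc2OC)c1
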